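The noon run held 4.00 times the charge of the summer run, under the same held gas phase. After 40.0 min it had turned over less of its charge than the summer run, 48.1 % against 56.8 %. Yet it had made 3.39 times as much target.

| flask | substrate | gas phase | remark | time |
|---|---|---|---|---|
| summer | 0.40 M | 41 mM (held) | run made earlier |  |
| noon | 1.6 M | 41 mM (held) | run made earlier |  |
| flask | 0.80 M | 41 mM (held) |  | 1.0 h |

| run | time / min | target / % |
|---|---|---|
| summer | 5.00 | 9.0 |
| summer | 12.0 | 20.2 |
| summer | 25.0 | 41.1 |
| summer | 40.0 | 56.8 |
| noon | 10.0 | 14.6 |
| noon | 20.0 | 24.0 |
| noon | 25.0 | 32.4 |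
| noon | 40.0 | 48.1 |

(each reading ± 1 percentage point)

- at the start none of the gas phase is in solution
- a reading or a percentage of target counts all its forms, free or not

- amount of target in percent of the substrate charged, at 12 min, 30 min and 1.0 h

Equal fractions would mean pseudo-first-order decay. A fixed gas supply shared out over the charge would mean a quarter of the summer fraction. The readings gave a ratio of 0.847, between the two.

So I wrote one rule for a run. L is the natural log of the charge over what is left, x is the fraction turned over, and L + bx = kt. Here b is the drag, the loss in kt per whole charge turned over, and I took it as proportional to the charge.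

The 40.0 min readings give L = 0.839 for summer and 0.656 for noon. Equating kt in the two runs, I read a summer drag of 0.135. That makes the flask's drag 0.271, and k = 0.0229 min⁻¹. Both are readings and carry the scatter.

I solved the flask by going round. At 1.0 h, no drag gave 74.7 %. Putting that back gave 69.0 %, and once more gave 69.5 %. The same two rounds gave 18.9 % then 20.0 % at 12 min, and 42.5 % then 43.6 % at 30 min.

The forecast gave 19.3 %, 43 % and 68 %, and noted “Gas-transfer limitation would give the same form”.

The flask gave 18.9 %, 42.8 % and 69.3 % of target, crystals counted in.

    gas phase ⇌ dissolved gas, rate k1*(csat - [dissolved gas]) (kL = 0.0240 s⁻¹)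
    crystals ⇌ target, rate k2*(cs2 - [target]) while solid is left; crystals form when [target] > cs2 (solubility = 43.0 mM, k = 0.0810 s⁻¹)
    substrate + dissolved gas → target (k = 0.00960 L mol⁻¹ s⁻¹)
    dissolved gas → decomposition product (k = 1.30 × 10⁻⁶ s⁻¹)

At 0.500 h the flask still held 57.2 % of its substrate, which used dissolved gas at 0.00440 s⁻¹ times the dissolved gas present, while the crossing ran at 0.024 s⁻¹ times the shortfall below saturation, a larger constant. The drag times the substrate left puts dissolved gas in this flask at 35.5 mM, and it stood at 34.6 mM, under the saturation of 41 mM.

The runs were generated by integration on assumed constants; scatter was added.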